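A small charge of free catalyst, 0.12 mM, works through a racemate of 10.0 mM in all, against 7.50 mM of partner. Each product takes one partner, so partner was the limiting reagent, and this flask had to stop at 7.50 mM of product with 2.50 mM of substrate never converted.

left-handed substrate 5.0 mM; partner 7.50 mM; free catalyst 0.12 mM; right-handed substrate 5.0 mM

    free catalyst + left-handed substrate ⇌ catalyst intermediate A (K1 = 490 /M, k1 = 95000 /M/s)
    free catalyst + right-handed substrate ⇌ catalyst intermediate B (K2 = 530 /M, k2 = 29000 /M/s)
    partner + catalyst intermediate A → free catalyst + left-handed product (k3 = 830 /M/s)
    partner + catalyst intermediate B → free catalyst + right-handed product (k4 = 280 /M/s)
    2 free catalyst ⇌ resting dimer, settled at all times (K5 = 7400 /M)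
    left-handed substrate ⇌ right-handed substrate (k6 = 0.11 /s)

- apparent order in partner when 50% of the left-handed substrate and right-handed substrate together are converted (percent change of the rate of making left-handed product for one percent more partner charged)
- apparent order in free catalyst when 50% of the left-handed substrate and right-handed substrate together are converted (percent change of the rate of making left-handed product for one percent more free catalyst charged)
- factor on the rate of making left-handed product when 50% of the left-handed substrate and right-handed substrate together are converted if partner is charged twice over

- free catalyst is single-handed; left-handed substrate and right-handed substrate are mirror images of each other, charged as a racemate, each of them at the stated concentration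
- for a step with 2 of a species take k times the square, and two of it per event
- charge of left-handed substrate (flask): 5.0 mM

I looked at the moment when 50% of both substrates together is converted, and I called it the mark. The conversion consumed 5.00 mM of partner, so 2.50 mM stood in the flask, and this partner left at the mark was what I carried.

The neighbouring flask differs in one line, partner charged twice over. It holds 5.00 mM of partner beyond the substrates, so there partner stops being the limiting reagent, and at the mark it keeps 10.0 mM.

To compare the two I counted lifetimes. Even with all the catalyst sitting as catalyst intermediate A under partner as charged, the mark takes at least 6.69 s, which is twice the racemisation half-life of 3.15 s. So I took the two substrates to stay nearly level in this flask. In the neighbouring flask the same bound is 3.35 s, about one racemisation half-life, so there I could not claim the same, and I took c(catalyst intermediate A) as equal in the two flasks at the mark only as a first estimate. On that estimate the rate, k3 times c(partner) times c(catalyst intermediate A), follows the partner left, which gives a factor of 4.00 for the neighbour. One percent more charge lands on a remainder much smaller than the charge, so I set the ceiling on the order in partner at 3.00. With resting dimer in the scheme, I went no further for free catalyst than a ceiling of 1.00.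

The forecast gave 2.8, 0.86 and 3.45, saying that “a small change in the charge is amplified roughly threefold”.

The flask gave 2.8 for partner, 0.87 for free catalyst and a factor of 3.47, with the mark reached at 23.6 s. Just past it, at 25.0 s, 46% of the left-handed substrate and 51% of the right-handed substrate remained of their charges. Carried on to a conversion of 0.7 as a fraction, the same subtraction leaves 0.500 mM of partner, a partner factor of 0.200 on the rate at the mark, and the flask's rate at 66.8 s stood at 0.17 of that rate.

The constants are made up; the rest is arithmetic.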